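**Retrosynthetic overview**

1. The last C–C bond made joins C3' of an intact, unprotected 2',4'-dihydroxychalcone (isoliquiritigenin; the arene carbon between its two phenolic oxygens) to C1 of the cyclohexene, by a Pd-catalysed, stereoretentive allylic C–H alkylation of an allylic acetate; a global desilylation then gives the target.
2. Enabling feature: C1 of the cyclohexene is allylic to the ring C2=C3(CH3) double bond, so C1–C2–C3 can be ionised to a π-allyl unit, and the arene carbon that bonds to it is flanked by the two OH groups of an acylresorcinol ring (a vinylogous acid, hence a soft carbon nucleophile).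
3. The cyclohexene is the only ring built. It comes from a catalytic asymmetric endo Diels–Alder reaction of a 2'-hydroxychalcone with (E)-1-acetoxy-3-methylbutadiene, which sets C5, C6 and the acetate-bearing C1 in one event; the acetate is the placeholder that the key step exchanges for the aryl group with retention.
4. The dienophile chalcone comes from an aldol condensation of a silylated 2,4-dihydroxybenzaldehyde with an acetophenone whose (E)-3-methylbut-1-enyl group is installed by iodination and Suzuki coupling.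

Key step: step 10

Remark on locants: in the cyclohexene names, C1 carries the acetate (later the aryl group), C3 the methyl group, C5 the 2,4-dioxygenated phenyl group and C6 the aroyl group. TBS = tert-butyldimethylsilyl.

Assumption: the (R)-VANOL borate is taken to shield the face of the chelated chalcone that leads to the (1S,5S,6R) adduct; if the opposite sense is found, the (S)-ligand is used with no other change.

**Route**

Step 1
Reactants: 1 2,4-dihydroxyacetophenone
Product: 2 1-(2,4-dihydroxy-3-iodophenyl)ethan-1-one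
Conditions: I2 (0.4 equiv), HIO3 (0.2 equiv), EtOH/H2O, 40 °C
Reagents that add atoms: iodine, II; iodic acid, OI(=O)=O
Why: Electrophilic aromatic iodination of the resorcinol ketone should go to the carbon between the two hydroxyl groups, the most activated position, and iodic acid re-oxidises the iodide so that all iodine is used.

Step 2
Reactants: 3 3-methylbut-1-yne
Product: 4 (E)-4,4,5,5-tetramethyl-2-(3-methylbut-1-en-1-yl)-1,3,2-dioxaborolane
Conditions: pinacolborane, Cp2Zr(H)Cl (5 mol %), Et3N (10 mol %), neat, 60 °C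
Reagents that add atoms: pinacolborane, CC1(C)OBOC1(C)C
Why: Zirconocene-catalysed hydroboration of a terminal alkyne adds H–B syn and anti-Markovnikov, which should give only the (E)-alkenylboronate.

Step 3
Reactants: 2 1-(2,4-dihydroxy-3-iodophenyl)ethan-1-one; 4 (E)-4,4,5,5-tetramethyl-2-(3-methylbut-1-en-1-yl)-1,3,2-dioxaborolane
Product: 5 1-{2,4-dihydroxy-3-[(E)-3-methylbut-1-en-1-yl]phenyl}ethan-1-one
Conditions: Pd(OAc)2 (3 mol %), SPhos (6 mol %), K3PO4, 1,4-dioxane/H2O (5:1), 70 °C
Reagents that add atoms: none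
Why: Suzuki–Miyaura coupling proceeds with retention of the alkene geometry, free phenols are tolerated under aqueous phosphate, and the biaryl phosphine should cope with the doubly ortho-substituted iodide.

Step 4
Reactants: 5 1-{2,4-dihydroxy-3-[(E)-3-methylbut-1-en-1-yl]phenyl}ethan-1-one
Product: 6 1-{4-(TBS-oxy)-2-hydroxy-3-[(E)-3-methylbut-1-en-1-yl]phenyl}ethan-1-one
Conditions: TBSCl (1.05 equiv), imidazole, CH2Cl2, 0 °C
Reagents that add atoms: tert-butyldimethylsilyl chloride, CC(C)(C)[Si](C)(C)Cl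
Why: Silylation of a phenol; the 2-hydroxyl is locked in a hydrogen bond to the ketone, so one equivalent of the silyl chloride should take only the 4-hydroxyl.

Step 5
Reactants: 7 2,4-dihydroxybenzaldehyde
Product: 8 2,4-bis(TBS-oxy)benzaldehyde
Conditions: TBSCl (2.3 equiv), imidazole, DMF, 25 °C
Reagents that add atoms: tert-butyldimethylsilyl chloride, CC(C)(C)[Si](C)(C)Cl
Why: Standard silylation of both phenols, which must be masked for the aldol condensation and for the boron-mediated cycloaddition.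

Step 6
Reactants: 6 1-{4-(TBS-oxy)-2-hydroxy-3-[(E)-3-methylbut-1-en-1-yl]phenyl}ethan-1-one; 8 2,4-bis(TBS-oxy)benzaldehyde
Product: 10 (E)-3-[2,4-bis(TBS-oxy)phenyl]-1-{4-(TBS-oxy)-2-hydroxy-3-[(E)-3-methylbut-1-en-1-yl]phenyl}prop-2-en-1-one, via β-hydroxy ketone aldol adduct 9 (not isolated)
Conditions: LiHMDS (3.3 equiv), THF, −78 °C; then 8, −78 → 25 °C; aq. NH4Cl
Reagents that add atoms: none
Why: Claisen–Schmidt aldol condensation through the lithium dianion of the ketone; the aldolate should eliminate by E1cB on warming to the conjugated (E)-enone, and the amide base avoids the hydroxide/alcohol media that strip aryl silyl ethers.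

Step 7
Reactants: 11 3-methylbut-2-enal
Product: 12 (E)-3-methylbuta-1,3-dien-1-yl acetate
Conditions: Ac2O, Et3N, DMAP (cat.), 80 °C; distillation
Reagents that add atoms: acetic anhydride, CC(=O)OC(C)=O
Why: O-Acylation of the extended dienolate of the enal (dienyl acetate formation) under equilibrating conditions should give the (E)-dienyl acetate as the main isomer.

Step 8
Reactants: 10 (E)-3-[2,4-bis(TBS-oxy)phenyl]-1-{4-(TBS-oxy)-2-hydroxy-3-[(E)-3-methylbut-1-en-1-yl]phenyl}prop-2-en-1-one; 12 (E)-3-methylbuta-1,3-dien-1-yl acetate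
Product: 13 (1S,5S,6R)-5-[2,4-bis(TBS-oxy)phenyl]-6-{4-(TBS-oxy)-2-hydroxy-3-[(E)-3-methylbut-1-en-1-yl]benzoyl}-3-methylcyclohex-2-en-1-yl acetate
Conditions: B(OPh)3 (20 mol %), (R)-VANOL (20 mol %), 5 Å MS, PhCF3, 25 °C; 12 (3 equiv)
Reagents that add atoms: none
Why: Chiral borate-mediated Diels–Alder reaction of a 2'-hydroxychalcone, in which the chelated phenol–ketone borate lowers the LUMO and the ligand shields one face (setting C5 and C6 absolutely); the 1-acetoxy and 3-methyl groups direct the same regiochemistry, the trans-enone fixes the C5/C6 trans relation, and the endo mode should place the acetate at C1 cis to the aroyl group.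

Step 9
Reactants: 13 (1S,5S,6R)-5-[2,4-bis(TBS-oxy)phenyl]-6-{4-(TBS-oxy)-2-hydroxy-3-[(E)-3-methylbut-1-en-1-yl]benzoyl}-3-methylcyclohex-2-en-1-yl acetate
Product: 14 (1S,5S,6R)-5-[2,4-bis(TBS-oxy)phenyl]-6-{2,4-bis(TBS-oxy)-3-[(E)-3-methylbut-1-en-1-yl]benzoyl}-3-methylcyclohex-2-en-1-yl acetate
Conditions: TBSOTf (1.2 equiv), 2,6-lutidine, CH2Cl2, −78 → 0 °C
Reagents that add atoms: tert-butyldimethylsilyl triflate, CC(C)(C)[Si](C)(C)OS(=O)(=O)C(F)(F)F
Why: A silyl triflate with a hindered pyridine base should silylate even the chelated, flanked phenol at low temperature, which removes the only internal nucleophile that could attack the π-allyl intermediate of the next step.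

Step 10
Reactants: 14 (1S,5S,6R)-5-[2,4-bis(TBS-oxy)phenyl]-6-{2,4-bis(TBS-oxy)-3-[(E)-3-methylbut-1-en-1-yl]benzoyl}-3-methylcyclohex-2-en-1-yl acetate; 15 isoliquiritigenin, (E)-1-(2,4-dihydroxyphenyl)-3-(4-hydroxyphenyl)prop-2-en-1-one
Product: 16 (E)-1-{3-[(1S,5S,6R)-5-[2,4-bis(TBS-oxy)phenyl]-6-{2,4-bis(TBS-oxy)-3-[(E)-3-methylbut-1-en-1-yl]benzoyl}-3-methylcyclohex-2-en-1-yl]-2,4-dihydroxyphenyl}-3-(4-hydroxyphenyl)prop-2-en-1-one
Conditions: Pd(PPh3)4 (5 mol %), Cs2CO3 (1.1 equiv), 15 (1.5 equiv), degassed THF, 40 → 60 °C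
Reagents that add atoms: none
Why: Proposed new method: Pd(0) should ionise the allylic acetate of 14 anti to the leaving group to give a π-allyl complex across C1–C2–C3 with palladium on the face opposite the C6 aroyl group, and the cesium phenoxide of 15 then attacks as a soft, outer-sphere carbon nucleophile through the resorcinol carbon between its two oxygens, after which the cyclohexadienone re-aromatises by tautomerisation. The closest known reaction type is the Tsuji–Trost (Friedel–Crafts-type) C-allylation of electron-rich phenols, naphthols and acylphloroglucinols, combined with the net retention (double inversion) that stabilised nucleophiles show on cyclic allylic acetates. No ring is closed. The new stereocentre (C1 of the cyclohexene, S) is fixed by the Diels–Alder-derived acetate through double inversion, so the aryl group should end cis to the aroyl group and trans to the C5 aryl group, while C5 and C6 are untouched. Three selectivities are needed: attack at the secondary allyl terminus and not at the methyl-bearing one (a quaternary centre would form there), C- over O-allylation (allyl ethers of this acidic phenol re-ionise under Pd(0), whereas C–C bond formation is irreversible), and C3' over C5' or the other phenol ring (C3' is the doubly oxygen-activated carbon of the vinylogous acid). The silyl ether on the 2'-oxygen of the aroyl group blocks intramolecular O-allylation, and elimination towards a dienone is held back by the mild base and the low temperature.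

Step 11
Reactants: 16 (E)-1-{3-[(1S,5S,6R)-5-[2,4-bis(TBS-oxy)phenyl]-6-{2,4-bis(TBS-oxy)-3-[(E)-3-methylbut-1-en-1-yl]benzoyl}-3-methylcyclohex-2-en-1-yl]-2,4-dihydroxyphenyl}-3-(4-hydroxyphenyl)prop-2-en-1-one
Product: 17 (E)-1-{3-[(1S,5S,6R)-6-{2,4-dihydroxy-3-[(E)-3-methylbut-1-en-1-yl]benzoyl}-5-(2,4-dihydroxyphenyl)-3-methylcyclohex-2-en-1-yl]-2,4-dihydroxyphenyl}-3-(4-hydroxyphenyl)prop-2-en-1-one (CNP0140882.1)
Conditions: TBAF (4.4 equiv), AcOH (4.4 equiv), THF, 0 °C, argon
Reagents that add atoms: none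
Why: Fluoride cleaves the four aryl silyl ethers under buffered, near-neutral conditions, so that neither acid-induced ketal or chroman formation nor base-induced epimerisation at C6 should occur and no stereocentre is touched.

**Compound list**

1 | 2,4-dihydroxyacetophenone | CC(=O)c1ccc(O)cc1O | starting material
2 | 1-(2,4-dihydroxy-3-iodophenyl)ethan-1-one | CC(=O)c1ccc(O)c(I)c1O | intermediate
3 | 3-methylbut-1-yne | CC(C)C#C | starting material
4 | (E)-4,4,5,5-tetramethyl-2-(3-methylbut-1-en-1-yl)-1,3,2-dioxaborolane | CC(C)/C=C/B1OC(C)(C)C(C)(C)O1 | intermediate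
5 | 1-{2,4-dihydroxy-3-[(E)-3-methylbut-1-en-1-yl]phenyl}ethan-1-one | CC(=O)c1ccc(O)c(/C=C/C(C)C)c1O | intermediate
6 | 1-{4-(TBS-oxy)-2-hydroxy-3-[(E)-3-methylbut-1-en-1-yl]phenyl}ethan-1-one | CC(=O)c1ccc(O[Si](C)(C)C(C)(C)C)c(/C=C/C(C)C)c1O | intermediate
7 | 2,4-dihydroxybenzaldehyde | O=Cc1ccc(O)cc1O | starting material
8 | 2,4-bis(TBS-oxy)benzaldehyde | O=Cc1ccc(O[Si](C)(C)C(C)(C)C)cc1O[Si](C)(C)C(C)(C)C | intermediate
9 | 3-[2,4-bis(TBS-oxy)phenyl]-3-hydroxy-1-{4-(TBS-oxy)-2-hydroxy-3-[(E)-3-methylbut-1-en-1-yl]phenyl}propan-1-one (racemic aldol adduct, not isolated) | OC(CC(=O)c1ccc(O[Si](C)(C)C(C)(C)C)c(/C=C/C(C)C)c1O)c1ccc(O[Si](C)(C)C(C)(C)C)cc1O[Si](C)(C)C(C)(C)C | intermediate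
10 | (E)-3-[2,4-bis(TBS-oxy)phenyl]-1-{4-(TBS-oxy)-2-hydroxy-3-[(E)-3-methylbut-1-en-1-yl]phenyl}prop-2-en-1-one | O=C(/C=C/c1ccc(O[Si](C)(C)C(C)(C)C)cc1O[Si](C)(C)C(C)(C)C)c1ccc(O[Si](C)(C)C(C)(C)C)c(/C=C/C(C)C)c1O | intermediate
11 | 3-methylbut-2-enal | CC(C)=CC=O | starting material
12 | (E)-3-methylbuta-1,3-dien-1-yl acetate | CC(=C)/C=C/OC(C)=O | intermediate
13 | (1S,5S,6R)-5-[2,4-bis(TBS-oxy)phenyl]-6-{4-(TBS-oxy)-2-hydroxy-3-[(E)-3-methylbut-1-en-1-yl]benzoyl}-3-methylcyclohex-2-en-1-yl acetate | CC1=C[C@H](OC(C)=O)[C@H](C(=O)c2ccc(O[Si](C)(C)C(C)(C)C)c(/C=C/C(C)C)c2O)[C@@H](c2ccc(O[Si](C)(C)C(C)(C)C)cc2O[Si](C)(C)C(C)(C)C)C1 | intermediate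
14 | (1S,5S,6R)-5-[2,4-bis(TBS-oxy)phenyl]-6-{2,4-bis(TBS-oxy)-3-[(E)-3-methylbut-1-en-1-yl]benzoyl}-3-methylcyclohex-2-en-1-yl acetate | CC1=C[C@H](OC(C)=O)[C@H](C(=O)c2ccc(O[Si](C)(C)C(C)(C)C)c(/C=C/C(C)C)c2O[Si](C)(C)C(C)(C)C)[C@@H](c2ccc(O[Si](C)(C)C(C)(C)C)cc2O[Si](C)(C)C(C)(C)C)C1 | intermediate
15 | isoliquiritigenin, (E)-1-(2,4-dihydroxyphenyl)-3-(4-hydroxyphenyl)prop-2-en-1-one | O=C(/C=C/c1ccc(O)cc1)c1ccc(O)cc1O | starting material
16 | (E)-1-{3-[(1S,5S,6R)-5-[2,4-bis(TBS-oxy)phenyl]-6-{2,4-bis(TBS-oxy)-3-[(E)-3-methylbut-1-en-1-yl]benzoyl}-3-methylcyclohex-2-en-1-yl]-2,4-dihydroxyphenyl}-3-(4-hydroxyphenyl)prop-2-en-1-one | CC1=C[C@H](c2c(O)ccc(C(=O)/C=C/c3ccc(O)cc3)c2O)[C@H](C(=O)c2ccc(O[Si](C)(C)C(C)(C)C)c(/C=C/C(C)C)c2O[Si](C)(C)C(C)(C)C)[C@@H](c2ccc(O[Si](C)(C)C(C)(C)C)cc2O[Si](C)(C)C(C)(C)C)C1 | intermediate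
17 | (E)-1-{3-[(1S,5S,6R)-6-{2,4-dihydroxy-3-[(E)-3-methylbut-1-en-1-yl]benzoyl}-5-(2,4-dihydroxyphenyl)-3-methylcyclohex-2-en-1-yl]-2,4-dihydroxyphenyl}-3-(4-hydroxyphenyl)prop-2-en-1-one | CC1=C[C@H](c2c(O)ccc(C(=O)/C=C/c3ccc(O)cc3)c2O)[C@H](C(=O)c2ccc(O)c(/C=C/C(C)C)c2O)[C@@H](c2ccc(O)cc2O)C1 | target

**Step count and risks**

Total step count: 11. Longest linear sequence: 8 steps (steps 1, 3, 4, 6, 8, 9, 10, 11).

Steps most likely to fail:

1. Step 10 (Proposed new method). The allyl unit may be delivered to the wrong nucleophilic site (a phenol oxygen, C5' or the other phenol ring), the chalcone nucleophile may isomerise towards its flavanone under base, and the π-allyl intermediate may lose the acidic proton next to the ketone and collapse by elimination. Fallback, using known chemistry: the polarity of the union is reversed and the arene position is fixed by a halogen. The fallback sets out from 10 and 2 and comes back at 17. Zirconium-catalysed hydroboration of 2-methylbut-1-en-3-yne with pinacolborane should give (E)-4,4,5,5-tetramethyl-2-(3-methylbuta-1,3-dien-1-yl)-1,3,2-dioxaborolane F1. Its endo Diels–Alder reaction with 10 under the borate conditions of step 8 should give the cis,trans allylic boronate 2-[(1S,5S,6S)-5-[2,4-bis(TBS-oxy)phenyl]-6-{4-(TBS-oxy)-2-hydroxy-3-[(E)-3-methylbut-1-en-1-yl]benzoyl}-3-methylcyclohex-2-en-1-yl]-4,4,5,5-tetramethyl-1,3,2-dioxaborolane F2 (same spatial arrangement as 13, boron in place of the acetate). Separately, Claisen–Schmidt condensation of 2 with 4-hydroxybenzaldehyde (KOH, EtOH/H2O) should give 3'-iodoisoliquiritigenin F3, which TBSCl/imidazole converts into (E)-1-[4-(TBS-oxy)-2-hydroxy-3-iodophenyl]-3-[4-(TBS-oxy)phenyl]prop-2-en-1-one F4. A stereoretentive, α-selective allyl–aryl Suzuki–Miyaura coupling of F2 with F4 (Pd(OAc)2/XPhos, K3PO4, THF/H2O) then forms the same aryl–C1 bond and should give the penta-silyl ether of the target F5. Desilylation as in step 11 returns to 17.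

2. Step 8. Facial selectivity and the endo/exo ratio may be poor with an oxygenated diene on this hindered, electron-rich chalcone, and the dienyl acetate may decompose under Lewis acid before it reacts. Fallback: enantiocontrol by catalyst is given up for resolution. Setting out from 10 and 12, the cycloaddition is run without chiral ligand (heat in toluene, or silica-supported silver nanoparticles), which should be endo-selective for a 1-acyloxydiene and give 13 together with its mirror image, (1R,5R,6S)-5-[2,4-bis(TBS-oxy)phenyl]-6-{4-(TBS-oxy)-2-hydroxy-3-[(E)-3-methylbut-1-en-1-yl]benzoyl}-3-methylcyclohex-2-en-1-yl acetate F6. Preparative chromatography on a chiral stationary phase then supplies 13, where the route is rejoined.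

3. Step 6. The aryl silyl ethers may be lost to the lithium hydroxide that the elimination releases, or the aldolate may revert or stall instead of eliminating. Fallback: a Lewis-acid aldol addition and a separate dehydration replace the enolate condensation. Setting out from 6, TMSOTf/Et3N should give the trimethylsilyl enol ether that is also O-silylated at the phenol, tert-butyldimethyl{3-[(E)-3-methylbut-1-en-1-yl]-2-(trimethylsilyloxy)-4-[1-(trimethylsilyloxy)vinyl]phenoxy}silane F7. A BF3·OEt2-mediated Mukaiyama aldol addition of F7 to 8 at −78 °C, followed by aqueous work-up, should give the β-hydroxy ketone 9, now isolated. Dehydration with catalytic PPTS in warm toluene comes back to the route at 10.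

**Further compounds**

F1 | step 10 | (E)-4,4,5,5-tetramethyl-2-(3-methylbuta-1,3-dien-1-yl)-1,3,2-dioxaborolane | CC(=C)/C=C/B1OC(C)(C)C(C)(C)O1
F2 | step 10 | 2-[(1S,5S,6S)-5-[2,4-bis(TBS-oxy)phenyl]-6-{4-(TBS-oxy)-2-hydroxy-3-[(E)-3-methylbut-1-en-1-yl]benzoyl}-3-methylcyclohex-2-en-1-yl]-4,4,5,5-tetramethyl-1,3,2-dioxaborolane | CC1=C[C@H](B2OC(C)(C)C(C)(C)O2)[C@H](C(=O)c2ccc(O[Si](C)(C)C(C)(C)C)c(/C=C/C(C)C)c2O)[C@@H](c2ccc(O[Si](C)(C)C(C)(C)C)cc2O[Si](C)(C)C(C)(C)C)C1
F3 | step 10 | 3'-iodoisoliquiritigenin, (E)-1-(2,4-dihydroxy-3-iodophenyl)-3-(4-hydroxyphenyl)prop-2-en-1-one | O=C(/C=C/c1ccc(O)cc1)c1ccc(O)c(I)c1O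
F4 | step 10 | (E)-1-[4-(TBS-oxy)-2-hydroxy-3-iodophenyl]-3-[4-(TBS-oxy)phenyl]prop-2-en-1-one | O=C(/C=C/c1ccc(O[Si](C)(C)C(C)(C)C)cc1)c1ccc(O[Si](C)(C)C(C)(C)C)c(I)c1O
F5 | step 10 | (E)-1-{3-[(1S,5S,6R)-5-[2,4-bis(TBS-oxy)phenyl]-6-{4-(TBS-oxy)-2-hydroxy-3-[(E)-3-methylbut-1-en-1-yl]benzoyl}-3-methylcyclohex-2-en-1-yl]-4-(TBS-oxy)-2-hydroxyphenyl}-3-[4-(TBS-oxy)phenyl]prop-2-en-1-one | CC1=C[C@H](c2c(O[Si](C)(C)C(C)(C)C)ccc(C(=O)/C=C/c3ccc(O[Si](C)(C)C(C)(C)C)cc3)c2O)[C@H](C(=O)c2ccc(O[Si](C)(C)C(C)(C)C)c(/C=C/C(C)C)c2O)[C@@H](c2ccc(O[Si](C)(C)C(C)(C)C)cc2O[Si](C)(C)C(C)(C)C)C1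
F6 | step 8 | (1R,5R,6S)-5-[2,4-bis(TBS-oxy)phenyl]-6-{4-(TBS-oxy)-2-hydroxy-3-[(E)-3-methylbut-1-en-1-yl]benzoyl}-3-methylcyclohex-2-en-1-yl acetate | CC1=C[C@@H](OC(C)=O)[C@@H](C(=O)c2ccc(O[Si](C)(C)C(C)(C)C)c(/C=C/C(C)C)c2O)[C@H](c2ccc(O[Si](C)(C)C(C)(C)C)cc2O[Si](C)(C)C(C)(C)C)C1
F7 | step 6 | tert-butyldimethyl{3-[(E)-3-methylbut-1-en-1-yl]-2-(trimethylsilyloxy)-4-[1-(trimethylsilyloxy)vinyl]phenoxy}silane | C=C(O[Si](C)(C)C)c1ccc(O[Si](C)(C)C(C)(C)C)c(/C=C/C(C)C)c1O[Si](C)(C)C
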